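A direct plan would take the central ring ready-made: stepwise oxidation of a protected catechol would give 4,5-bis(benzyloxy)-o-benzoquinone A1.
Both free ring carbons of A1 would be arylated with 4-(benzyloxy)benzenediazonium tetrafluoroborate A2 to give terphenylquinone A3.
A3 would be reduced and benzoylated to the tetrabenzyl ether dibenzoate A4, and hydrogenolysis would finish the synthesis.
Weakest point one would be the twofold radical C–H arylation of the o-quinone: it would have to form both hindered biaryl bonds next to the carbonyl groups on a substrate class where this is not established, against azo coupling and mono/diaryl mixtures.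
Weakest point two would be the oxidation-level detour (phenol, o-quinone, catechol): it would spend steps without forming any skeletal bond and pass through a sensitive o-quinone.
Weakest point three would be the reductive benzoylation: it would have to acylate two hydroxyls wedged between an aryl ring and each other, on an air-sensitive catechol that carries all the material.

Plan of the new route:
With the central ring numbered as in the target name (C1/C2 benzoyloxy, C3/C6 aryl, C4/C5 hydroxy), the retrosynthesis cuts C3–C4 and C5–C6 (Diels–Alder), then C1–C6 and C2–C3 (double Claisen).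
The enabling feature is the mirror plane of the central benzene ring through the midpoints of C1–C2 and C4–C5: the ring divides into a symmetric diene C6–C1–C2–C3 (both aryl rings, both ester oxygens) and a symmetric dienophile C4–C5 (both free hydroxyl oxygens).
C1–C2 comes from diethyl oxalate, C4–C5 from vinylene carbonate, and C3 and C6 from a dibenzyl sulfone whose SO2 group acidifies the benzylic carbons, locks the diene s-cis in a thiophene 1,1-dioxide and then leaves as a gas.
Ring order: the outer benzene rings are bought, the thiophene dioxide ring is made as a temporary scaffold, and the central benzene ring is formed last.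
No biaryl bond is made, no quinone is handled, and the ester/hydroxyl pattern is fixed by which component brings which oxygen pair, so no hindered late acylation is needed.

Key step: step 4

Assumption: enediol 6 is written as its dienediol tautomer and adduct 9 as an endo/exo mixture; neither affects the outcome, since step 3 traps the dienediol and both adducts give 10.

Step 1
Reactants: 1 4-(benzyloxy)benzyl chloride (2 equiv)
Product: 3 bis[4-(benzyloxy)benzyl] sulfone, via sulfinate salt 2 (not isolated)
Conditions: HOCH2SO2Na·2H2O (0.55 equiv), K2CO3 (1.2 equiv), Bu4NI (5 mol %), DMF, rt to 60 °C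
Reagents that add atoms: sodium hydroxymethanesulfinate, [Na+].[O-]S(=O)CO
Why: Sulfone synthesis by twofold S-alkylation of a sulfoxylate equivalent, in which HOCH2SO2Na is S-benzylated and loses formaldehyde to give sulfinate 2, whose soft sulfur is benzylated by a second molecule of the activated benzylic chloride 1, and no stereocentre is formed.

Step 2
Reactants: 3 bis[4-(benzyloxy)benzyl] sulfone; 4 diethyl oxalate
Product: 6 2,5-bis[4-(benzyloxy)phenyl]-3,4-dihydroxythiophene 1,1-dioxide, via open-chain keto ester 5 (not isolated)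
Conditions: NaOEt (2.5 equiv), EtOH/THF, reflux; then 1 M HCl, 0 °C
Reagents that add atoms: none
Why: Hinsberg-type double Claisen condensation, in which each benzylic C–H (acidified by the sulfonyl group and its aryl ring) is C-acylated by one ester group of the oxalate, the second acylation closing the five-membered ring in a 5-exo-trig mode, and formation of the doubly deprotonated enediolate of 6 pulls the equilibria forward; the stereocentre of 5 disappears on enolisation.

Step 3
Reactants: 6 2,5-bis[4-(benzyloxy)phenyl]-3,4-dihydroxythiophene 1,1-dioxide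
Product: 7 2,5-bis[4-(benzyloxy)phenyl]-1,1-dioxothiophene-3,4-diyl dibenzoate
Conditions: BzCl (2.5 equiv), pyridine (4 equiv), CH2Cl2, 0 °C to rt
Reagents that add atoms: benzoyl chloride, O=C(Cl)c1ccccc1
Why: O-Acylation of an acidic cyclic enediol with an acyl chloride, in which only the two enol oxygens can react because the ring carbons carry no hydrogen in the dienediol and the sulfonyl oxygens cannot enolise, so the benzoates are placed on the two oxalate-derived oxygens that become O–C1 and O–C2 of the target.

Step 4
Reactants: 7 2,5-bis[4-(benzyloxy)phenyl]-1,1-dioxothiophene-3,4-diyl dibenzoate; 8 vinylene carbonate (1,3-dioxol-2-one)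
Product: 11 4,7-bis[4-(benzyloxy)phenyl]-2-oxo-1,3-benzodioxole-5,6-diyl dibenzoate, via sulfone-bridged adduct 9 (not isolated), via cis-dihydro carbonate 10 (not isolated)
Conditions: 8 (10 equiv), BHT (2 mol %), o-dichlorobenzene, sealed tube, 170 °C (−SO2); evaporate; then DDQ (1.3 equiv), PhCl, 80 °C
Reagents that add atoms: none
Why: The electron-poor, s-cis-locked diene C2=C3–C4=C5 of thiophene dioxide 7 should undergo a [4+2] cycloaddition of inverse electron demand with the cis-enediol carbonate 8, the 7-thiabicyclo[2.2.1]heptene 7,7-dioxide 9 should lose SO2 by cheletropic extrusion at the reaction temperature, and DDQ should remove the two remaining ring hydrogens of 10 (hydride abstraction from the allylic C–H to a cation stabilised by the 4-(benzyloxy)phenyl group, then proton loss) to give the benzene ring. The closest known reaction type is the Diels–Alder/SO2-extrusion benzannulation of substituted thiophene 1,1-dioxides with alkenes followed by dehydrogenation, combined with the use of vinylene carbonate as a cis-enediol dienophile. The central six-membered ring is closed by an intermolecular, concerted suprafacial [4+2] cycloaddition that forms both new bonds (C3–C4 and C5–C6 of the target) in the same event. The four sp3 centres of 9 and the two cis ring-fusion centres of 10 are set by the suprafacial addition but are all erased by extrusion and aromatisation, so endo/exo selectivity is irrelevant and any double-bond isomers of 10 converge on 11. No regioselectivity is needed because diene and dienophile each have a mirror plane; the chemoselectivity needed is dehydrogenation in preference to elimination of the allylic carbonate, which is secured by the cis ring fusion (each C–H is anti to the neighbouring C–O, so thermal syn-elimination is unavailable) and by the absence of acid or base, while aryl benzyl ethers are not attacked by DDQ under anhydrous conditions.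

Step 5
Reactants: 11 4,7-bis[4-(benzyloxy)phenyl]-2-oxo-1,3-benzodioxole-5,6-diyl dibenzoate
Product: 12 3,6-bis[4-(benzyloxy)phenyl]-4,5-dihydroxy-1,2-phenylene dibenzoate
Conditions: NaHCO3 (2 equiv), THF/H2O 3:1, degassed, 0 °C to rt; then 1 M HCl
Reagents that add atoms: none
Why: Chemoselective hydrolysis of a strained five-membered diaryl carbonate, whose exposed carbonyl carbon is attacked by hydroxide or water several orders of magnitude faster than the hindered aryl benzoates and whose ring-opened monocarbonate loses CO2 at once; the freed hydroxyls are meta and para to the ester oxygens, so no acyl shift can follow.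

Step 6
Reactants: 12 3,6-bis[4-(benzyloxy)phenyl]-4,5-dihydroxy-1,2-phenylene dibenzoate
Product: 13 4,5-dihydroxy-3,6-bis(4-hydroxyphenyl)-1,2-phenylene dibenzoate (target, achiral)
Conditions: H2 (1 atm), 10% Pd/C, THF/EtOAc 1:1, rt; filter under Ar
Reagents that add atoms: none
Why: Catalytic hydrogenolysis of the two aryl benzyl ethers, to which aryl benzoates and the free catechol are inert in a neutral aprotic medium; the product is achiral.

Compound list
1 | 4-(benzyloxy)benzyl chloride | ClCc1ccc(OCc2ccccc2)cc1 | starting material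
2 | sodium [4-(benzyloxy)phenyl]methanesulfinate | [Na+].[O-]S(=O)Cc1ccc(OCc2ccccc2)cc1 | intermediate
3 | bis[4-(benzyloxy)benzyl] sulfone | O=S(=O)(Cc1ccc(OCc2ccccc2)cc1)Cc1ccc(OCc2ccccc2)cc1 | intermediate
4 | diethyl oxalate | CCOC(=O)C(=O)OCC | starting material
5 | ethyl 3-[4-(benzyloxy)phenyl]-3-{[4-(benzyloxy)benzyl]sulfonyl}-2-oxopropanoate (racemic, present as its sodium enolate) | CCOC(=O)C(=O)C(c1ccc(OCc2ccccc2)cc1)S(=O)(=O)Cc1ccc(OCc2ccccc2)cc1 | intermediate
6 | 2,5-bis[4-(benzyloxy)phenyl]-3,4-dihydroxythiophene 1,1-dioxide | OC1=C(c2ccc(OCc3ccccc3)cc2)S(=O)(=O)C(c2ccc(OCc3ccccc3)cc2)=C1O | intermediate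
7 | 2,5-bis[4-(benzyloxy)phenyl]-1,1-dioxothiophene-3,4-diyl dibenzoate | O=C(OC1=C(c2ccc(OCc3ccccc3)cc2)S(=O)(=O)C(c2ccc(OCc3ccccc3)cc2)=C1OC(=O)c1ccccc1)c1ccccc1 | intermediate
8 | vinylene carbonate (1,3-dioxol-2-one) | O=C1OC=CO1 | starting material
9 | Diels–Alder adduct: 7-thiabicyclo[2.2.1]hept-2-ene 7,7-dioxide with 4-(benzyloxy)phenyl at C1 and C4, benzoyloxy at C2 and C3, and a cis-fused cyclic carbonate across C5 and C6 (endo/exo mixture, each meso) | O=C1OC2C(O1)C1(c3ccc(OCc4ccccc4)cc3)C(OC(=O)c3ccccc3)=C(OC(=O)c3ccccc3)C2(c2ccc(OCc3ccccc3)cc2)S1(=O)=O | intermediate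
10 | cis-4,7-bis[4-(benzyloxy)phenyl]-2-oxo-3a,7a-dihydro-1,3-benzodioxole-5,6-diyl dibenzoate (3aR,7aS, meso) | O=C1O[C@@H]2[C@H](O1)C(c1ccc(OCc3ccccc3)cc1)=C(OC(=O)c1ccccc1)C(OC(=O)c1ccccc1)=C2c1ccc(OCc2ccccc2)cc1 | intermediate
11 | 4,7-bis[4-(benzyloxy)phenyl]-2-oxo-1,3-benzodioxole-5,6-diyl dibenzoate | O=C1Oc2c(O1)c(-c1ccc(OCc3ccccc3)cc1)c(OC(=O)c1ccccc1)c(OC(=O)c1ccccc1)c2-c1ccc(OCc2ccccc2)cc1 | intermediate
12 | 3,6-bis[4-(benzyloxy)phenyl]-4,5-dihydroxy-1,2-phenylene dibenzoate | O=C(Oc1c(OC(=O)c2ccccc2)c(-c2ccc(OCc3ccccc3)cc2)c(O)c(O)c1-c1ccc(OCc2ccccc2)cc1)c1ccccc1 | intermediate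
13 | 4,5-dihydroxy-3,6-bis(4-hydroxyphenyl)-1,2-phenylene dibenzoate | O=C(Oc1c(OC(=O)c2ccccc2)c(-c2ccc(O)cc2)c(O)c(O)c1-c1ccc(O)cc1)c1ccccc1 | target

Total step count: 6. Longest linear sequence: 6 steps (1 to 13).

Steps most likely to fail

Step 4. The cycloaddition may be too slow at the two aryl-bearing termini of the sulfonyl-bridged diene, so that thermal polymerisation of 8 or eliminative loss of a ring oxygen from 10 overtakes the benzannulation. The fallback keeps the disconnection but exchanges the sulfonyl bridge for a carbonyl bridge, since cyclopentadienones are far more reactive dienes. It sets out from 4. Commercial 4-(benzyloxy)phenylacetic acid F1 would be self-condensed with decarboxylation (DCC, DMAP, CH2Cl2, rt) to 1,3-bis[4-(benzyloxy)phenyl]propan-2-one F2. The classical double Claisen condensation of F2 with 4 (NaOEt, EtOH) would give 2,5-bis[4-(benzyloxy)phenyl]-3,4-dihydroxycyclopenta-2,4-dien-1-one F3, the enolised cyclopentane-1,2,4-trione. Benzoylation (BzCl, pyridine) would give 3,4-bis(benzoyloxy)-2,5-bis[4-(benzyloxy)phenyl]cyclopenta-2,4-dien-1-one F4, whose symmetric constitution would have to be confirmed. Heating F4 with 8 would give the carbonyl-bridged adduct F5, which would lose CO and come back to the route at 10 (then DDQ to 11).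

Step 2. The second, ring-closing C-acylation may not keep pace with retro-Claisen cleavage of keto ester 5 by ethoxide, because the alkoxy-substituted benzylic sulfone is a weak carbon acid. The fallback replaces the reversible one-pot condensation by a stepwise, kinetically controlled construction that uses no alkoxide; it makes no new compound. It sets out from 3, which would be lithiated with LiN(iPr)2 (2.1 equiv, THF, −78 °C) and C-acylated with ethyl chlorooxoacetate to give 5, now isolated. The dianion of 5, generated with LiN(SiMe3)2 (2.2 equiv, THF, −78 to 0 °C), would close the ring by intramolecular acylation at the second benzylic carbon, and acid work-up would come back to the route at 6.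

Step 5. Benzoate may be lost by competing hydrolysis, or the freed electron-rich catechol may oxidise under the basic conditions. The fallback introduces the two hydroxyls oxidatively, with no carbonate and no hydrolysis. It sets out from 7, which would be heated with bis(pinacolatoboryl)ethyne F6 (o-dichlorobenzene, 180 °C). The sulfone-bridged norbornadiene adduct F7 would lose SO2 to give directly the arene 3,6-bis[4-(benzyloxy)phenyl]-4,5-bis(4,4,5,5-tetramethyl-1,3,2-dioxaborolan-2-yl)-1,2-phenylene dibenzoate F8, without a dihydro stage. Oxidation of both C–B bonds under non-nucleophilic conditions (KHSO5, aqueous acetone, NaHCO3 buffer, 0 °C; Na2S2O4 work-up) would come back to the route at 12.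

Further compounds
F1 | step 4 | 4-(benzyloxy)phenylacetic acid | OC(=O)Cc1ccc(OCc2ccccc2)cc1
F2 | step 4 | 1,3-bis[4-(benzyloxy)phenyl]propan-2-one | O=C(Cc1ccc(OCc2ccccc2)cc1)Cc1ccc(OCc2ccccc2)cc1
F3 | step 4 | 2,5-bis[4-(benzyloxy)phenyl]-3,4-dihydroxycyclopenta-2,4-dien-1-one | O=C1C(c2ccc(OCc3ccccc3)cc2)=C(O)C(O)=C1c1ccc(OCc2ccccc2)cc1
F4 | step 4 | 3,4-bis(benzoyloxy)-2,5-bis[4-(benzyloxy)phenyl]cyclopenta-2,4-dien-1-one | O=C1C(c2ccc(OCc3ccccc3)cc2)=C(OC(=O)c2ccccc2)C(OC(=O)c2ccccc2)=C1c1ccc(OCc2ccccc2)cc1
F5 | step 4 | carbonyl-bridged adduct: 7-oxobicyclo[2.2.1]hept-2-ene with 4-(benzyloxy)phenyl at C1 and C4, benzoyloxy at C2 and C3, and a cis-fused cyclic carbonate across C5 and C6 (endo/exo mixture) | O=C1OC2C(O1)C1(c3ccc(OCc4ccccc4)cc3)C(OC(=O)c3ccccc3)=C(OC(=O)c3ccccc3)C2(c2ccc(OCc3ccccc3)cc2)C1=O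
F0 | step 2 | none | none
F6 | step 5 | bis(pinacolatoboryl)ethyne | CC1(C)OB(C#CB2OC(C)(C)C(C)(C)O2)OC1(C)C
F7 | step 5 | sulfone-bridged adduct: 7-thiabicyclo[2.2.1]hepta-2,5-diene 7,7-dioxide with 4-(benzyloxy)phenyl at C1 and C4, benzoyloxy at C2 and C3, and pinacolatoboryl at C5 and C6 | O=C(OC1=C(OC(=O)c2ccccc2)C2(c3ccc(OCc4ccccc4)cc3)C(B3OC(C)(C)C(C)(C)O3)=C(B3OC(C)(C)C(C)(C)O3)C1(c1ccc(OCc3ccccc3)cc1)S2(=O)=O)c1ccccc1
F8 | step 5 | 3,6-bis[4-(benzyloxy)phenyl]-4,5-bis(4,4,5,5-tetramethyl-1,3,2-dioxaborolan-2-yl)-1,2-phenylene dibenzoate | O=C(Oc1c(OC(=O)c2ccccc2)c(-c2ccc(OCc3ccccc3)cc2)c(B2OC(C)(C)C(C)(C)O2)c(B2OC(C)(C)C(C)(C)O2)c1-c1ccc(OCc2ccccc2)cc1)c1ccccc1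
A1 | direct plan | 4,5-bis(benzyloxy)cyclohexa-3,5-diene-1,2-dione | O=C1C=C(OCc2ccccc2)C(OCc2ccccc2)=CC1=O
A2 | direct plan | 4-(benzyloxy)benzenediazonium tetrafluoroborate | N#[N+]c1ccc(OCc2ccccc2)cc1.F[B-](F)(F)F
A3 | direct plan | 4,5-bis(benzyloxy)-3,6-bis[4-(benzyloxy)phenyl]cyclohexa-3,5-diene-1,2-dione | O=C1C(c2ccc(OCc3ccccc3)cc2)=C(OCc2ccccc2)C(OCc2ccccc2)=C(c2ccc(OCc3ccccc3)cc2)C1=O
A4 | direct plan | 4,5-bis(benzyloxy)-3,6-bis[4-(benzyloxy)phenyl]-1,2-phenylene dibenzoate | O=C(Oc1c(OC(=O)c2ccccc2)c(-c2ccc(OCc3ccccc3)cc2)c(OCc2ccccc2)c(OCc2ccccc2)c1-c1ccc(OCc2ccccc2)cc1)c1ccccc1
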